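The trap in a flask charged between two earlier runs is a straight line through their percentages: a loss that is a fixed amount in mM, and not a fixed share, counts in percent as one over the charge and does not lie on that line.

| setting | dawn | noon | flask |
|---|---|---|---|
| electrophile | 11 mM (fed, over 2.5 min) | 24 mM (fed, over 2.5 min) | 16 mM (fed, over 2.5 min) |
| free base | 4.8 mM | 4.8 mM | 4.80 mM |
| protonated nucleophile | 40 mM | 40 mM | 40.0 mM |
| protic impurity | 4.8 mM | 4.8 mM | 4.80 mM |
| remark | run made earlier | run made earlier |  |
| time |  |  | 3.0 min |

- dawn (time / min: electrophile / %, product / %): 0.200: 4.8, 0.9; 0.333: 5.6, 0; 0.500: 6.4, 0.7; 0.833: 9.0, 1.9; 1.33: 14.9, 2.6; 2.50: 43.9, 7.8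
- noon (time / min: electrophile / %, product / %): 0.200: 4.7, 0; 0.333: 6.3, 0; 0.500: 8.9, 0.3; 0.833: 15.4, 0.5; 1.33: 28.4, 2.4; 2.50: 50.0, 8.9

(readings scatter by 0.5 percentage points)

- the earlier runs were read with a standard deviation of 0.5 percentage points
- percentages count the whole charge, also what has not yet gone in
- the earlier runs do not show how much of nucleophile is bound; that part of a forecast is a guess

1. part of the electrophile that has reacted at 3.0 min
2. share of the unused nucleophile that is free and not bound as protonated nucleophile, at 3.0 min

In the noon run at 0.833 min, I reckon from the readings 4.18 mM of what has been fed to be neither electrophile nor product, against 4.8 mM of protic impurity, so I take it that each protic impurity quenches one electrophile, the impurity being the limiting reagent of that step in the noon run. The impurity tax of this flask is 30.0%, by which I mean c(protic impurity) over the charge of electrophile; at dawn it was 43.6% and at noon 20.0%.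

My first way to the end of the feed is the straight line: electrophile reacted, 56.1% at dawn and 50.0% at noon, gives 53.8% for this flask. My second way takes the tax off first: of what the tax leaves, the later loss took 22.1% at dawn and 37.5% at noon, the line through these gives 28.0%, and the flask stands at 49.6%. The first way cheats, since its line puts the tax at 34.5%, 4.5 percentage points above the true quotient, against a gap of 4.2 points between the ways.

Fed electrophile has waited 1.25 min on average, so the later loss runs at about 0.263 /min, and carrying that past the feed I commit to 55.8% reacted at 3.0 min. The bound share stands in no run; c(free base) over c(protonated nucleophile) is 12.0% at the start, and I guess somewhat lower later.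

The forecast, “Interpolating between dawn and noon”, gives 64% reacted, more than my figure, and 5% free.

The flask gives 58.6% reacted and 8.93% free.

    electrophile + nucleophile → acid set free + product (k = 0.560 /M/s)
    nucleophile + acid set free ⇌ protonated nucleophile, settled at all times (K = 4100 /M)
    acid set free + free base ⇌ salt of the base, settled at all times (K = 1.60 × 10⁷ /M)
    2 electrophile → homo dimer (k = 0.298 /M/s)
    electrophile + protic impurity → quenched substrate (k = 20.9 /M/s)

My figure lies 2.8 points below the flask's, and in this flask quenched substrate stands at 30.0% at 3.00 min, where the tax said 30.0%, with protic impurity at 0%. The neighbouring flask charged with 40 mM of electrophile, the other charges held, has a tax of 12.0%. That neighbour reacts to 66.3% at 3.00 min, and its quenched substrate stands at 12.0%.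

The numbers in the tables are calculated on assumed constants, and the scatter is random.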